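Ring A is made de novo: its six carbons come from a furan (four) and a terminal alkyne (two), held together by the O1–C2–C3 unit of the dihydrofuran, which already carries both stereocentres. A single gold-catalysed furan–yne cycloisomerisation of the 2-alkoxyfuran 11 forms C3a–C7a, C4–C5 and C4–O, closing the dihydrofuran ring and ring A at once. The feature exploited is the substitution of ring A: a phenol at C4 beside the ring fusion (C3a), the ether oxygen O1 on C7a and a carbon substituent at C6. The precursor is the benzyl-protected anti (1S,2R) 1,2-diaryl-but-3-ynyl ether of methyl 5-hydroxyfuran-3-carboxylate.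

Key step: step 6

Remarks on the chemistry
- Assumption: (S)-BINOL is taken to direct the alkynylzinc to the Si face of aldehyde 1, as in titanium–BINOL dialkylzinc additions; if the sense proves opposite, (R)-BINOL is used and nothing else changes.
- All aryl oxygens are carried as benzyl ethers, not methyl ethers. The last step can then be run at −78 °C with a cation scavenger, which suits a stilbene next to an acid-labile 2-(2,4-dioxygenated aryl) dihydrofuran better than hot BBr3.
- The alkyne stays silylated until after the copper-catalysed etherification, because a free terminal alkyne would form a copper acetylide.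
- The furan ester is kept through the key step as an electron-withdrawing group: it tames the alkoxyfuran and biases the opening of the arene oxide.
- No structural error was found in the key-step precursor or product. The propargylic carbon is R in 11 and S (as C3) in 14 only because ethynyl ranks below the aryl group while C3a ranks above it; no bond at a stereocentre is touched.

Step 1
Reactants: 1 3,5-bis(benzyloxy)benzaldehyde; 2 ethynyltri(propan-2-yl)silane
Product: 4 (1R)-1-[3,5-bis(benzyloxy)phenyl]-3-[tri(propan-2-yl)silyl]prop-2-yn-1-ol, via alkynylzinc 3 (not isolated)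
Conditions: 2 (2.2 equiv), Et2Zn (2 equiv), toluene, reflux; then (S)-BINOL (40 mol%), Ti(OiPr)4 (50 mol%), Et2O, rt; then 1, rt
Reagents that add atoms: none
Why: Titanium–BINOL-catalysed asymmetric alkynylation of an aromatic aldehyde with an alkynylzinc is established for aryl aldehydes, and delivery of the alkynyl group to the Si face of 1 by the (S)-BINOL–titanium complex should set the R carbinol centre.

Step 2
Reactants: 4 (1R)-1-[3,5-bis(benzyloxy)phenyl]-3-[tri(propan-2-yl)silyl]prop-2-yn-1-ol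
Product: 5 (1R)-1-[3,5-bis(benzyloxy)phenyl]-3-[tri(propan-2-yl)silyl]prop-2-yn-1-yl methanesulfonate
Conditions: MsCl, Et3N, CH2Cl2, −40 °C; used crude at once
Reagents that add atoms: methanesulfonyl chloride, CS(=O)(=O)Cl
Why: Mesylation (O-sulfonylation) leaves the C–O bond and hence the R configuration untouched, and the meta-alkoxy groups do not stabilise a benzylic cation, so the mesylate should hold at low temperature for immediate use.

Step 3
Reactants: 5 (1R)-1-[3,5-bis(benzyloxy)phenyl]-3-[tri(propan-2-yl)silyl]prop-2-yn-1-yl methanesulfonate; 6 2,4-bis(benzyloxy)benzaldehyde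
Product: 8 (1S,2S)-1-[2,4-bis(benzyloxy)phenyl]-2-[3,5-bis(benzyloxy)phenyl]-4-[tri(propan-2-yl)silyl]but-3-yn-1-ol (anti), via allenylzinc mesylate 7 (not isolated)
Conditions: Pd(OAc)2 (5 mol%), PPh3 (5 mol%), Et2Zn (3 equiv), THF, −78 → −20 °C
Reagents that add atoms: none
Why: In this Marshall propargylation, zerovalent palladium opens the mesylate by anti SN2′ oxidative addition and transmetalation gives the allenylzinc 7, whose SE2′ addition to 6 through a cyclic six-membered transition state transfers the chirality of 5 to C2 (S, net inversion) and sets C1 (S) anti to it because the aldehyde aryl group avoids the allenyl aryl group.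

Step 4
Reactants: 8 (1S,2S)-1-[2,4-bis(benzyloxy)phenyl]-2-[3,5-bis(benzyloxy)phenyl]-4-[tri(propan-2-yl)silyl]but-3-yn-1-ol; 9 methyl 5-bromofuran-3-carboxylate
Product: 10 methyl 5-{[(1S,2S)-1-[2,4-bis(benzyloxy)phenyl]-2-[3,5-bis(benzyloxy)phenyl]-4-[tri(propan-2-yl)silyl]but-3-yn-1-yl]oxy}furan-3-carboxylate
Conditions: CuI (10 mol%), 3,4,7,8-tetramethyl-1,10-phenanthroline (20 mol%), Cs2CO3 (2 equiv), 4 Å MS, toluene, 100 °C
Reagents that add atoms: none
Why: Ullmann-type C–O coupling of a secondary alcohol with a heteroaryl bromide under monovalent copper with a phenanthroline ligand forms the furyl ether at oxygen without touching either stereocentre, the silyl cap preventing copper acetylide formation.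

Step 5
Reactants: 10 methyl 5-{[(1S,2S)-1-[2,4-bis(benzyloxy)phenyl]-2-[3,5-bis(benzyloxy)phenyl]-4-[tri(propan-2-yl)silyl]but-3-yn-1-yl]oxy}furan-3-carboxylate
Product: 11 methyl 5-{[(1S,2R)-1-[2,4-bis(benzyloxy)phenyl]-2-[3,5-bis(benzyloxy)phenyl]but-3-yn-1-yl]oxy}furan-3-carboxylate
Conditions: Bu4NF (1.1 equiv), wet THF, 0 °C, short reaction time
Reagents that add atoms: none
Why: Fluoride-induced protodesilylation of the alkynylsilane frees the terminal alkyne, and short contact at 0 °C should keep the doubly activated propargylic C–H from isomerising to the allene while the ester and furyl ether are inert to fluoride.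

Step 6
Reactants: 11 methyl 5-{[(1S,2R)-1-[2,4-bis(benzyloxy)phenyl]-2-[3,5-bis(benzyloxy)phenyl]but-3-yn-1-yl]oxy}furan-3-carboxylate
Product: 14 methyl (2S,3S)-2-[2,4-bis(benzyloxy)phenyl]-3-[3,5-bis(benzyloxy)phenyl]-4-hydroxy-2,3-dihydro-1-benzofuran-6-carboxylate, via oxepine 12 (not isolated), via arene oxide 13 (not isolated)
Conditions: Ph3PAuNTf2 (5 mol%), 4 Å MS, CH2Cl2, 0 °C → rt
Reagents that add atoms: none
Why: Proposed new method: Cationic monovalent gold activates the terminal alkyne of 11 and the furan C2=C3 bond adds in a 5-exo-dig sense, the ether-bearing furan carbon bonding to the internal alkyne carbon (C3a–C7a) to give a cyclopropyl gold carbene; cleavage of the furan C–O bond then gives a formyl-conjugated dienyl carbene, the formyl oxygen adds to the carbene carbon (C4–O) to give oxepine 12, a 6π electrocyclisation (C4–C5) gives arene oxide 13, and opening of its C5–O bond with loss of the C4 hydrogen gives phenol 14. The closest known reaction type is the gold-catalysed furan–yne cycloisomerisation of furfuryl propargyl ethers and amines to ring-fused phenols, which has the same three-atom tether but a carbon instead of an oxygen on the furan. The dihydrofuran ring closes by 5-exo-dig attack on the gold-bound alkyne and ring A by 6π electrocyclisation of the oxepine. No stereocentre is formed: C2 and C3 come unchanged from the anti tether of 11, which is why 14 is trans. The first selectivity needed is bonding of the alkyne to the ether-bearing furan carbon and not only to its more nucleophilic C–H neighbour; the O–C–C tether makes only the five-membered closure productive, a first bond from the neighbouring carbon gives a dioxy-stabilised cation that the vinylgold can still close to the same cyclopropyl carbene, and the adjacent ester shields and deactivates that carbon. The second is the direction of arene oxide opening, where the ester on C6 sits on a charge-bearing carbon of the cation that would leave the hydroxyl on C5, so C5–O cleavage, which leaves it on C4, should be favoured.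

Step 7
Reactants: 14 methyl (2S,3S)-2-[2,4-bis(benzyloxy)phenyl]-3-[3,5-bis(benzyloxy)phenyl]-4-hydroxy-2,3-dihydro-1-benzofuran-6-carboxylate
Product: 15 (2S,3S)-2-[2,4-bis(benzyloxy)phenyl]-3-[3,5-bis(benzyloxy)phenyl]-6-(hydroxymethyl)-2,3-dihydro-1-benzofuran-4-ol
Conditions: LiAlH4 (3 equiv), THF, 0 °C; Rochelle salt work-up
Reagents that add atoms: none
Why: Hydride reduction of the aryl ester to the benzylic alcohol proceeds on the aluminium phenoxide formed first (hence the excess) and should leave the benzyl ethers, the C2–O bond and both stereocentres untouched.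

Step 8
Reactants: 15 (2S,3S)-2-[2,4-bis(benzyloxy)phenyl]-3-[3,5-bis(benzyloxy)phenyl]-6-(hydroxymethyl)-2,3-dihydro-1-benzofuran-4-ol
Product: 16 (2S,3S)-2-[2,4-bis(benzyloxy)phenyl]-3-[3,5-bis(benzyloxy)phenyl]-4-hydroxy-2,3-dihydro-1-benzofuran-6-carbaldehyde
Conditions: activated MnO2 (15 equiv), CH2Cl2, rt
Reagents that add atoms: none
Why: MnO2 oxidation is selective for benzylic alcohols under neutral conditions, so the free phenol, the benzyl ethers and the acid-sensitive 2-aryl dihydrofuran should survive.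

Step 9
Reactants: 17 1-(benzyloxy)-4-(chloromethyl)benzene
Product: 18 diethyl {[4-(benzyloxy)phenyl]methyl}phosphonate
Conditions: P(OEt)3 (3 equiv), neat, 140 °C
Reagents that add atoms: triethyl phosphite, CCOP(OCC)OCC
Why: The Michaelis–Arbuzov reaction of a benzylic chloride with triethyl phosphite gives the benzylphosphonate directly, the chloroethane leaving the hot mixture.

Step 10
Reactants: 16 (2S,3S)-2-[2,4-bis(benzyloxy)phenyl]-3-[3,5-bis(benzyloxy)phenyl]-4-hydroxy-2,3-dihydro-1-benzofuran-6-carbaldehyde; 18 diethyl {[4-(benzyloxy)phenyl]methyl}phosphonate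
Product: 19 (2S,3S)-2-[2,4-bis(benzyloxy)phenyl]-3-[3,5-bis(benzyloxy)phenyl]-6-{(E)-2-[4-(benzyloxy)phenyl]ethenyl}-2,3-dihydro-1-benzofuran-4-ol
Conditions: 18 (1.5 equiv), KOtBu (3.5 equiv), THF, 0 °C → rt; then aq. NH4Cl
Reagents that add atoms: none
Why: Horner–Wadsworth–Emmons olefination of a benzylphosphonate anion with an aromatic aldehyde should give the E-stilbene, the extra base only converting the C4 phenol, which is meta to the formyl group and so does not deactivate it, into its phenoxide.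

Step 11
Reactants: 19 (2S,3S)-2-[2,4-bis(benzyloxy)phenyl]-3-[3,5-bis(benzyloxy)phenyl]-6-{(E)-2-[4-(benzyloxy)phenyl]ethenyl}-2,3-dihydro-1-benzofuran-4-ol
Product: 20 (2S,3S)-2-(2,4-dihydroxyphenyl)-3-(3,5-dihydroxyphenyl)-6-[(E)-2-(4-hydroxyphenyl)ethenyl]-2,3-dihydro-1-benzofuran-4-ol
Conditions: BCl3 (10 equiv), pentamethylbenzene (15 equiv), CH2Cl2, −78 °C; MeOH quench
Reagents that add atoms: none
Why: Lewis-acid debenzylation with BCl3 and pentamethylbenzene as a non-basic benzyl cation scavenger cleaves aryl benzyl ethers at −78 °C without reducing or alkylating the stilbene, and any reversible opening of the C2–O bond should reclose to the more stable trans isomer with C3 unchanged.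

Compound list
1 | 3,5-bis(benzyloxy)benzaldehyde | O=Cc1cc(OCc2ccccc2)cc(OCc2ccccc2)c1 | starting material
2 | ethynyltri(propan-2-yl)silane | C#C[Si](C(C)C)(C(C)C)C(C)C | starting material
3 | ethyl{[tri(propan-2-yl)silyl]ethynyl}zinc (alkynylzinc, not isolated) | CC[Zn]C#C[Si](C(C)C)(C(C)C)C(C)C | intermediate
4 | (1R)-1-[3,5-bis(benzyloxy)phenyl]-3-[tri(propan-2-yl)silyl]prop-2-yn-1-ol | O[C@@H](C#C[Si](C(C)C)(C(C)C)C(C)C)c1cc(OCc2ccccc2)cc(OCc2ccccc2)c1 | intermediate
5 | (1R)-1-[3,5-bis(benzyloxy)phenyl]-3-[tri(propan-2-yl)silyl]prop-2-yn-1-yl methanesulfonate | CS(=O)(=O)O[C@@H](C#C[Si](C(C)C)(C(C)C)C(C)C)c1cc(OCc2ccccc2)cc(OCc2ccccc2)c1 | intermediate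
6 | 2,4-bis(benzyloxy)benzaldehyde | O=Cc1ccc(OCc2ccccc2)cc1OCc1ccccc1 | starting material
7 | {(aS)-3-[3,5-bis(benzyloxy)phenyl]-1-[tri(propan-2-yl)silyl]propa-1,2-dien-1-yl}zinc methanesulfonate, zinc on the allene face anti to the departed mesylate (allenylzinc mesylate, not isolated) | [H]C(c1cc(OCc2ccccc2)cc(OCc2ccccc2)c1)=[C@]=C([Si](C(C)C)(C(C)C)C(C)C)[Zn]OS(C)(=O)=O | intermediate
8 | (1S,2S)-1-[2,4-bis(benzyloxy)phenyl]-2-[3,5-bis(benzyloxy)phenyl]-4-[tri(propan-2-yl)silyl]but-3-yn-1-ol (anti) | O[C@H](c1ccc(OCc2ccccc2)cc1OCc1ccccc1)[C@H](C#C[Si](C(C)C)(C(C)C)C(C)C)c1cc(OCc2ccccc2)cc(OCc2ccccc2)c1 | intermediate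
9 | methyl 5-bromofuran-3-carboxylate | COC(=O)c1coc(Br)c1 | starting material
10 | methyl 5-{[(1S,2S)-1-[2,4-bis(benzyloxy)phenyl]-2-[3,5-bis(benzyloxy)phenyl]-4-[tri(propan-2-yl)silyl]but-3-yn-1-yl]oxy}furan-3-carboxylate | COC(=O)c1coc(O[C@H](c2ccc(OCc3ccccc3)cc2OCc2ccccc2)[C@H](C#C[Si](C(C)C)(C(C)C)C(C)C)c2cc(OCc3ccccc3)cc(OCc3ccccc3)c2)c1 | intermediate
11 | methyl 5-{[(1S,2R)-1-[2,4-bis(benzyloxy)phenyl]-2-[3,5-bis(benzyloxy)phenyl]but-3-yn-1-yl]oxy}furan-3-carboxylate (anti; key-step precursor) | COC(=O)c1coc(O[C@H](c2ccc(OCc3ccccc3)cc2OCc2ccccc2)[C@H](C#C)c2cc(OCc3ccccc3)cc(OCc3ccccc3)c2)c1 | intermediate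
12 | oxepine: methyl (2S,3S)-2-[2,4-bis(benzyloxy)phenyl]-3-[3,5-bis(benzyloxy)phenyl]-2,3-dihydrofuro[3,2-c]oxepine carboxylate, seven-membered ring O–C4=C3a–C7a=C7–C6(CO2Me)=C5 with atoms labelled as in 14 (not isolated) | COC(=O)C1=COC=C2C(=C1)O[C@H](c1ccc(OCc3ccccc3)cc1OCc1ccccc1)[C@H]2c1cc(OCc2ccccc2)cc(OCc2ccccc2)c1 | intermediate
13 | arene oxide: methyl (2S,3S)-2-[2,4-bis(benzyloxy)phenyl]-3-[3,5-bis(benzyloxy)phenyl]-4,5-epoxy-2,3,4,5-tetrahydro-1-benzofuran-6-carboxylate, oxirane on either face (not isolated) | COC(=O)C1=CC2=C(C3OC13)[C@H](c1cc(OCc3ccccc3)cc(OCc3ccccc3)c1)[C@@H](c1ccc(OCc3ccccc3)cc1OCc1ccccc1)O2 | intermediate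
14 | methyl (2S,3S)-2-[2,4-bis(benzyloxy)phenyl]-3-[3,5-bis(benzyloxy)phenyl]-4-hydroxy-2,3-dihydro-1-benzofuran-6-carboxylate (trans; key-step product) | COC(=O)c1cc(O)c2c(c1)O[C@H](c1ccc(OCc3ccccc3)cc1OCc1ccccc1)[C@H]2c1cc(OCc2ccccc2)cc(OCc2ccccc2)c1 | intermediate
15 | (2S,3S)-2-[2,4-bis(benzyloxy)phenyl]-3-[3,5-bis(benzyloxy)phenyl]-6-(hydroxymethyl)-2,3-dihydro-1-benzofuran-4-ol | OCc1cc(O)c2c(c1)O[C@H](c1ccc(OCc3ccccc3)cc1OCc1ccccc1)[C@H]2c1cc(OCc2ccccc2)cc(OCc2ccccc2)c1 | intermediate
16 | (2S,3S)-2-[2,4-bis(benzyloxy)phenyl]-3-[3,5-bis(benzyloxy)phenyl]-4-hydroxy-2,3-dihydro-1-benzofuran-6-carbaldehyde | O=Cc1cc(O)c2c(c1)O[C@H](c1ccc(OCc3ccccc3)cc1OCc1ccccc1)[C@H]2c1cc(OCc2ccccc2)cc(OCc2ccccc2)c1 | intermediate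
17 | 1-(benzyloxy)-4-(chloromethyl)benzene | ClCc1ccc(OCc2ccccc2)cc1 | starting material
18 | diethyl {[4-(benzyloxy)phenyl]methyl}phosphonate | CCOP(=O)(Cc1ccc(OCc2ccccc2)cc1)OCC | intermediate
19 | (2S,3S)-2-[2,4-bis(benzyloxy)phenyl]-3-[3,5-bis(benzyloxy)phenyl]-6-{(E)-2-[4-(benzyloxy)phenyl]ethenyl}-2,3-dihydro-1-benzofuran-4-ol | c1ccccc1COc1ccc(/C=C/c2cc(O)c3c(c2)O[C@H](c2ccc(OCc4ccccc4)cc2OCc2ccccc2)[C@H]3c2cc(OCc4ccccc4)cc(OCc4ccccc4)c2)cc1 | intermediate
20 | (2S,3S)-2-(2,4-dihydroxyphenyl)-3-(3,5-dihydroxyphenyl)-6-[(E)-2-(4-hydroxyphenyl)ethenyl]-2,3-dihydro-1-benzofuran-4-ol | Oc1ccc(/C=C/c2cc(O)c3c(c2)O[C@H](c2ccc(O)cc2O)[C@H]3c2cc(O)cc(O)c2)cc1 | target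

Total step count: 11
Longest linear sequence: 10 steps (steps 1–8, 10 and 11; step 9 is a side branch)

Steps most likely to fail

1. Step 6 (gold cascade). The cascade may be diverted in three ways: closure through the furan C–H carbon next to the ether carbon followed by protodeauration (plain hydroarylation); acid-promoted hydrolysis of the ketene-acetal-like alkoxyfuran; or opening of the arene oxide towards C5, para to O1, which would put the hydroxyl on the wrong carbon. The fallback sets out from 8 and returns at 14, using known reactions only and the same O1–C2–C3 tether. The alkoxide of 8 (NaH, THF, 0 °C) displaces chloride from methyl 6-chloropyridazine-4-carboxylate by SNAr to give methyl 6-{[(1S,2S)-1-[2,4-bis(benzyloxy)phenyl]-2-[3,5-bis(benzyloxy)phenyl]-4-[tri(propan-2-yl)silyl]but-3-yn-1-yl]oxy}pyridazine-4-carboxylate F1. Bu4NF then frees the terminal alkyne, methyl 6-{[(1S,2R)-1-[2,4-bis(benzyloxy)phenyl]-2-[3,5-bis(benzyloxy)phenyl]but-3-yn-1-yl]oxy}pyridazine-4-carboxylate F2. Deprotonation with LiN(SiMe3)2 in the presence of 2-isopropoxy-4,4,5,5-tetramethyl-1,3,2-dioxaborolane (−78 °C, then HCl in Et2O) gives the alkynylboronate, methyl 6-{[(1S,2S)-1-[2,4-bis(benzyloxy)phenyl]-2-[3,5-bis(benzyloxy)phenyl]-4-(4,4,5,5-tetramethyl-1,3,2-dioxaborolan-2-yl)but-3-yn-1-yl]oxy}pyridazine-4-carboxylate F3. Heating (1,2-dichlorobenzene, about 180 °C) brings about the intramolecular inverse-electron-demand Diels–Alder reaction of the pyridazine with the alkyne and loss of N2. This should give methyl (2S,3S)-2-[2,4-bis(benzyloxy)phenyl]-3-[3,5-bis(benzyloxy)phenyl]-4-(4,4,5,5-tetramethyl-1,3,2-dioxaborolan-2-yl)-2,3-dihydro-1-benzofuran-6-carboxylate F4, in which boron marks C4. Oxidation with NaBO3·4H2O (THF/H2O) then gives 14.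

2. Step 4 (copper etherification). Transfer of the hindered secondary benzylic alkoxide at copper may be slow, and at 100 °C with base it competes with retro-addition or epimerisation of the alkoxide and with transesterification of the furan ester. The fallback sets out from 8 and returns at 10 by building the furan on the oxygen instead of coupling to it. KH and trichloroethylene (THF, rt) convert 8 into its (E)-1,2-dichlorovinyl ether, 1,3-bis(benzyloxy)-4-[(1S,2S)-2-[3,5-bis(benzyloxy)phenyl]-1-{[(E)-1,2-dichloroethenyl]oxy}-4-[tri(propan-2-yl)silyl]but-3-yn-1-yl]benzene F5. n-BuLi (2.2 equiv, −78 °C, then MeOH) gives the ethynyl ether, 1,3-bis(benzyloxy)-4-[(1S,2S)-2-[3,5-bis(benzyloxy)phenyl]-1-(ethynyloxy)-4-[tri(propan-2-yl)silyl]but-3-yn-1-yl]benzene F6. Rh2(OAc)4 (2 mol%) with methyl 2-diazo-3-oxopropanoate (CH2Cl2, rt) then effects the carbenoid formal [3+2] furan synthesis: the terminal ynol ether carbon attacks the carbenoid and the formyl oxygen closes onto the alkoxy-bearing carbon, giving 10.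

3. Step 3 (Marshall propargylation). Ionisation of the benzylic mesylate or racemisation of the aryl-substituted allenylpalladium or allenylzinc may erode the enantiomeric purity, and an open transition state may leak to the syn diastereomer. The fallback takes purity from resolution instead of chirality transfer; it sets out from 8 as obtained and returns at 8. Esterification with (S)-O-acetylmandelic acid (DCC, DMAP, CH2Cl2) gives (1S,2S)-1-[2,4-bis(benzyloxy)phenyl]-2-[3,5-bis(benzyloxy)phenyl]-4-[tri(propan-2-yl)silyl]but-3-yn-1-yl (2S)-2-(acetyloxy)-2-phenylacetate F7. This ester is separated from the esters of the enantiomer and of the syn isomer by chromatography or crystallisation and cleaved with LiOH (THF/H2O, 0 °C) to pure 8.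

Further compounds
F1 | step 6 | methyl 6-{[(1S,2S)-1-[2,4-bis(benzyloxy)phenyl]-2-[3,5-bis(benzyloxy)phenyl]-4-[tri(propan-2-yl)silyl]but-3-yn-1-yl]oxy}pyridazine-4-carboxylate | COC(=O)c1cnnc(O[C@H](c2ccc(OCc3ccccc3)cc2OCc2ccccc2)[C@H](C#C[Si](C(C)C)(C(C)C)C(C)C)c2cc(OCc3ccccc3)cc(OCc3ccccc3)c2)c1
F2 | step 6 | methyl 6-{[(1S,2R)-1-[2,4-bis(benzyloxy)phenyl]-2-[3,5-bis(benzyloxy)phenyl]but-3-yn-1-yl]oxy}pyridazine-4-carboxylate | COC(=O)c1cnnc(O[C@H](c2ccc(OCc3ccccc3)cc2OCc2ccccc2)[C@H](C#C)c2cc(OCc3ccccc3)cc(OCc3ccccc3)c2)c1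
F3 | step 6 | methyl 6-{[(1S,2S)-1-[2,4-bis(benzyloxy)phenyl]-2-[3,5-bis(benzyloxy)phenyl]-4-(4,4,5,5-tetramethyl-1,3,2-dioxaborolan-2-yl)but-3-yn-1-yl]oxy}pyridazine-4-carboxylate | COC(=O)c1cnnc(O[C@H](c2ccc(OCc3ccccc3)cc2OCc2ccccc2)[C@H](C#CB2OC(C)(C)C(C)(C)O2)c2cc(OCc3ccccc3)cc(OCc3ccccc3)c2)c1
F4 | step 6 | methyl (2S,3S)-2-[2,4-bis(benzyloxy)phenyl]-3-[3,5-bis(benzyloxy)phenyl]-4-(4,4,5,5-tetramethyl-1,3,2-dioxaborolan-2-yl)-2,3-dihydro-1-benzofuran-6-carboxylate | COC(=O)c1cc(B3OC(C)(C)C(C)(C)O3)c2c(c1)O[C@H](c1ccc(OCc3ccccc3)cc1OCc1ccccc1)[C@H]2c1cc(OCc2ccccc2)cc(OCc2ccccc2)c1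
F5 | step 4 | 1,3-bis(benzyloxy)-4-[(1S,2S)-2-[3,5-bis(benzyloxy)phenyl]-1-{[(E)-1,2-dichloroethenyl]oxy}-4-[tri(propan-2-yl)silyl]but-3-yn-1-yl]benzene | Cl/C=C(/Cl)O[C@H](c1ccc(OCc2ccccc2)cc1OCc1ccccc1)[C@H](C#C[Si](C(C)C)(C(C)C)C(C)C)c1cc(OCc2ccccc2)cc(OCc2ccccc2)c1
F6 | step 4 | 1,3-bis(benzyloxy)-4-[(1S,2S)-2-[3,5-bis(benzyloxy)phenyl]-1-(ethynyloxy)-4-[tri(propan-2-yl)silyl]but-3-yn-1-yl]benzene | C#CO[C@H](c1ccc(OCc2ccccc2)cc1OCc1ccccc1)[C@H](C#C[Si](C(C)C)(C(C)C)C(C)C)c1cc(OCc2ccccc2)cc(OCc2ccccc2)c1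
F7 | step 3 | (1S,2S)-1-[2,4-bis(benzyloxy)phenyl]-2-[3,5-bis(benzyloxy)phenyl]-4-[tri(propan-2-yl)silyl]but-3-yn-1-yl (2S)-2-(acetyloxy)-2-phenylacetate | CC(=O)O[C@@H](c1ccccc1)C(=O)O[C@H](c1ccc(OCc2ccccc2)cc1OCc1ccccc1)[C@H](C#C[Si](C(C)C)(C(C)C)C(C)C)c1cc(OCc2ccccc2)cc(OCc2ccccc2)c1
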